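**Retrosynthetic overview**
1. GA50 ⇐ Wittig methylenation of a 16-ketone and deprotection ⇐ β-face OsO4 dihydroxylation of a 2-ene; ring A is closed last by ring-closing metathesis (C2=C3).
2. 19,10-Lactone and C4 ⇐ intramolecular Michael addition of a C10-O-propionate to a C5=C6 benzyl enoate, then convex-face aldol at C4; C10 carbinol ⇐ allyl addition to a C10 ketone; C7 ⇐ carbonylation of the C6 enol triflate.
3. C12 and C9 ⇐ ketoreductase reduction of the C12 enone carbonyl, then hydroxyl-directed hydrogenation of C9=C11.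
4. Ring D ⇐ gold-catalysed 5-exo-dig cyclisation of an α′-silyl dienol ether onto an angular propargyl group.
5. Rings B and C ⇐ (S)-proline Hajos–Parrish annulation of an achiral triketone (sets C8); ring order: B and C together, then D, then the lactone, then A.

Assumption: the given SMILES is taken as the structure to be made, with hydroxyls at C2, C3 and C12 (gibberellane numbering) and the 12-OH syn to the C15–C16 bridge.

Convention: from 11 on, atoms carry the gibberellane locants they have in the target. "BCD core" means ring B (C5, C6, C8, C9, C10) fused through C8–C9 to the bicyclo[3.2.1]octane made of ring C (C8, C9, C11, C12, C13, C14) and the C15–C16 bridge from C8 to C13. β is the face of ring B that carries H9, H5 and the C15–C16 bridge; α is the face that carries C14 and, later, the lactone. The 12-oxygen is always syn to the C15–C16 bridge (12R).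

**Route**

Step 1
Reactants: 1 cyclopentane-1,3-dione; 2 propargyl bromide (3-bromoprop-1-yne)
Product: 3 2-(prop-2-yn-1-yl)cyclopentane-1,3-dione
Conditions: NaOH (1 equiv), H2O, rt → 60 °C
Reagents that add atoms: none
Why: C-alkylation (SN2) of the dione enolate with an activated propargylic halide; no stereocentre is formed.

Step 2
Reactants: 3 2-(prop-2-yn-1-yl)cyclopentane-1,3-dione; 4 methyl vinyl ketone
Product: 5 2-(3-oxobutyl)-2-(prop-2-yn-1-yl)cyclopentane-1,3-dione
Conditions: H2O, AcOH (cat.), 70 °C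
Reagents that add atoms: none
Why: Michael addition of the soft dione enolate to the enone gives the prochiral triketone.

Step 3
Reactants: 5 2-(3-oxobutyl)-2-(prop-2-yn-1-yl)cyclopentane-1,3-dione
Product: 7 (R)-7a-(prop-2-yn-1-yl)-2,3,7,7a-tetrahydro-1H-indene-1,5(6H)-dione, via aldol ketol 6 (not isolated)
Conditions: (S)-proline (30 mol%), DMF, rt, 72 h; then H2SO4 (cat.), 95 °C
Reagents that add atoms: none
Why: Hajos–Parrish–Eder–Sauer–Wiechert reaction, in which the proline enamine of the side-chain ketone attacks one of the two enantiotopic ring carbonyls and so fixes quaternary C8 in the same spatial sense as the (S)-Hajos–Parrish ketone, after which acid dehydrates the ketol.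

Step 4
Reactants: 7 (R)-7a-(prop-2-yn-1-yl)-2,3,7,7a-tetrahydro-1H-indene-1,5(6H)-dione
Product: 8 (1S,7aR)-1-hydroxy-7a-(prop-2-yn-1-yl)-1,2,3,6,7,7a-hexahydro-5H-inden-5-one
Conditions: NaBH4 (0.3 equiv), EtOH, −20 °C
Reagents that add atoms: none
Why: Chemoselective borohydride reduction of the saturated cyclopentanone over the enone, with hydride entering anti to the angular propargyl group so that the OH is cis to it.

Step 5
Reactants: 8 (1S,7aR)-1-hydroxy-7a-(prop-2-yn-1-yl)-1,2,3,6,7,7a-hexahydro-5H-inden-5-one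
Product: 9 (1S,7aR)-1-(benzyloxy)-7a-(prop-2-yn-1-yl)-1,2,3,6,7,7a-hexahydro-5H-inden-5-one
Conditions: BnOC(=NH)CCl3, TfOH (cat.), CH2Cl2/cyclohexane, 0 °C → rt
Reagents that add atoms: benzyl 2,2,2-trichloroacetimidate, ClC(Cl)(Cl)C(=N)OCc1ccccc1
Why: Acid-catalysed O-benzylation with the trichloroacetimidate avoids base (no enone deprotonation, no alkyne metalation) and gives an ether that survives steps 6–12.

Step 6
Reactants: 9 (1S,7aR)-1-(benzyloxy)-7a-(prop-2-yn-1-yl)-1,2,3,6,7,7a-hexahydro-5H-inden-5-one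
Product: 10 (1S,7aR)-1-(benzyloxy)-5-(tert-butyldimethylsilyloxy)-7a-(prop-2-yn-1-yl)-2,3,7,7a-tetrahydro-1H-indene (2-silyloxy diene, used crude)
Conditions: LiN(i-Pr)2 (1.05 equiv), THF, −78 °C; then TBSCl, HMPA, −78 → 0 °C
Reagents that add atoms: tert-butyldimethylsilyl chloride, CC(C)(C)[Si](C)(C)Cl
Why: Kinetic α′-deprotonation of the enone (the future C13) gives the cross-conjugated dienolate, which is trapped on oxygen.

Step 7
Reactants: 10 2-silyloxy diene
Product: 11 BCD core: 6β-benzyloxy-16-methylidene-9(11)-en-12-one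
Conditions: Ph3PAuCl (5 mol%), AgBF4 (5 mol%), CH2Cl2/MeOH (10:1), rt
Reagents that add atoms: none
Why: Gold-catalysed 5-exo-dig carbocyclisation of the silyl enol ether onto the activated alkyne (Conia-ene type) forms C13–C16 and the exocyclic alkene, and bridgehead C13 can only form on the face that carries the propargyl group.

Step 8
Reactants: 11 BCD core: 6β-benzyloxy-16-methylidene-9(11)-en-12-one
Product: 12 BCD core: 6β-benzyloxy-9(11)-ene-12,16-dione
Conditions: OsO4 (2 mol%), NaIO4 (3 equiv), 2,6-lutidine, dioxane/H2O (3:1), rt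
Reagents that add atoms: sodium periodate, [Na+].[O-]I(=O)(=O)=O
Why: Lemieux–Johnson cleavage takes the electron-rich 1,1-disubstituted alkene and leaves the electron-poor enone, giving the C16 ketone that carries the methylidene group back in step 27.

Step 9
Reactants: 12 BCD core: 6β-benzyloxy-9(11)-ene-12,16-dione
Product: 13 BCD core: 6β-benzyloxy-16,16-ethylenedioxy-9(11)-en-12-one
Conditions: (TMSOCH2)2, TMSOTf (5 mol%), CH2Cl2, −78 → −20 °C
Reagents that add atoms: 1,2-bis(trimethylsilyloxy)ethane, C[Si](C)(C)OCCO[Si](C)(C)C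
Why: Noyori ketalisation protects the saturated C16 ketone selectively over the conjugated C12 ketone.

Step 10
Reactants: 13 BCD core: 6β-benzyloxy-16,16-ethylenedioxy-9(11)-en-12-one
Product: 14 BCD core: 6β-benzyloxy-16,16-ethylenedioxy-9(11)-en-12-ol (12R, OH syn to the C15–C16 bridge)
Conditions: ketoreductase (KRED, panel-selected), NADP+ (cat.), i-PrOH (10 vol%), phosphate buffer pH 7/DMSO (9:1), 30 °C
Reagents that add atoms: none
Why: Ketoreductase-catalysed 1,2-reduction in which NADPH hydride is delivered to the C12 face anti to the C15–C16 bridge, so the enzyme sets C12 and leaves the C=C untouched.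

Step 11
Reactants: 14 BCD core: 6β-benzyloxy-16,16-ethylenedioxy-9(11)-en-12-ol
Product: 15 BCD core: 6β-benzyloxy-16,16-ethylenedioxy-9β-H-12-ol
Conditions: H2 (1 atm), [Ir(cod)(PCy3)(py)]PF6 (10 mol%), CH2Cl2, rt
Reagents that add atoms: none
Why: Hydroxyl-directed hydrogenation, in which iridium bound to the allylic 12-OH delivers H2 to the same face of C9=C11, so H9 ends cis to the OH and to the C15–C16 bridge (9β-H).

Step 12
Reactants: 15 BCD core: 6β-benzyloxy-16,16-ethylenedioxy-9β-H-12-ol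
Product: 16 BCD core: 6β-benzyloxy-12-(tert-butyldimethylsilyloxy)-16,16-ethylenedioxy-9β-H
Conditions: TBSCl, imidazole, DMF, 40 °C
Reagents that add atoms: tert-butyldimethylsilyl chloride, CC(C)(C)[Si](C)(C)Cl
Why: Silylation protects the 12-OH, which must stay masked whenever C16 is a free ketone under base (retro-aldol risk).

Step 13
Reactants: 16 BCD core: 6β-benzyloxy-12-OTBS-16,16-ethylenedioxy-9β-H
Product: 17 BCD core: 12-OTBS-16,16-ethylenedioxy-9β-H-6β-ol
Conditions: H2 (1 atm), Pd/C (10%), EtOAc, rt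
Reagents that add atoms: none
Why: Hydrogenolysis of the benzyl ether is clean because no C=C bond remains, and the silyl ether and ketal are inert.

Step 14
Reactants: 17 BCD core: 12-OTBS-16,16-ethylenedioxy-9β-H-6β-ol
Product: 18 BCD core: 12-OTBS-16,16-ethylenedioxy-9β-H-6-one
Conditions: Dess–Martin periodinane, NaHCO3, CH2Cl2, rt
Reagents that add atoms: none
Why: Dess–Martin oxidation of the secondary alcohol under buffered, non-epimerising conditions.

Step 15
Reactants: 18 BCD core: 12-OTBS-16,16-ethylenedioxy-9β-H-6-one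
Product: 19 BCD core: 12-OTBS-16,16-ethylenedioxy-9β-H-5-en-6-yl trifluoromethanesulfonate
Conditions: KN(SiMe3)2, THF, −78 °C; then PhNTf2
Reagents that add atoms: N-phenylbis(trifluoromethanesulfonimide), O=S(=O)(N(c1ccccc1)S(=O)(=O)C(F)(F)F)C(F)(F)F
Why: Enol triflate formation is regiospecific because the ketone can enolise only toward C5 (C8 is quaternary).

Step 16
Reactants: 19 BCD core 5-en-6-yl triflate
Product: 20 benzyl BCD-core 12-OTBS-16,16-ethylenedioxy-9β-H-5-ene-6-carboxylate
Conditions: Pd(OAc)2 (5 mol%), PPh3 (10 mol%), CO (1 atm), BnOH, Et3N, DMF, 60 °C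
Reagents that add atoms: carbon monoxide, [C-]#[O+]; benzyl alcohol, OCc1ccccc1
Why: Palladium-catalysed alkoxycarbonylation of the vinyl triflate installs C7 as a benzyl ester (as for steroidal 17-enol triflates next to a quaternary centre).

Step 17
Reactants: 20 benzyl BCD-core 5-ene-6-carboxylate
Product: 21 benzyl BCD-core 12-OTBS-16,16-ethylenedioxy-9β-H-10-oxo-5-ene-6-carboxylate
Conditions: Rh2(cap)4 (dirhodium tetracaprolactamate, 1 mol%), t-BuOOH (70% aq., 5 equiv), K2CO3, CH2Cl2, rt
Reagents that add atoms: tert-butyl hydroperoxide, CC(C)(C)OO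
Why: Allylic C–H oxidation at C10, the only allylic CH2 of the enoate, and C9, now α to the ketone, keeps the cis B/C fusion, which is the thermodynamically preferred one (as in 15-oxo steroids).

Step 18
Reactants: 21 benzyl BCD-core 10-oxo-5-ene-6-carboxylate
Product: 22 benzyl BCD-core 10β-allyl-10α-hydroxy-12-OTBS-16,16-ethylenedioxy-9β-H-5-ene-6-carboxylate
Conditions: CH2=CHCH2MgBr (1.3 equiv), THF, −78 °C
Reagents that add atoms: allylmagnesium bromide, C=CC[Mg]Br
Why: Grignard 1,2-addition to the ring-B ketone from the convex β face (C11 and ring C block the α face), giving 10β-allyl and 10α-OH.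

Step 19
Reactants: 22 benzyl BCD-core 10β-allyl-10α-hydroxy-5-ene-6-carboxylate
Product: 23 benzyl BCD-core 10β-allyl-10α-propionyloxy-12-OTBS-16,16-ethylenedioxy-9β-H-5-ene-6-carboxylate
Conditions: LiN(SiMe3)2, THF, −78 °C; then EtCOCl, −78 → 0 °C
Reagents that add atoms: propionyl chloride, CCC(=O)Cl
Why: O-acylation of the lithium alkoxide of the hindered tertiary alcohol, with lithium and low temperature chosen to suppress anionic oxy-Cope rearrangement.

Step 20
Reactants: 23 benzyl BCD-core 10β-allyl-10α-propionyloxy-5-ene-6-carboxylate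
Product: 24 benzyl 10β-allyl-4-methyl-12-OTBS-16,16-ethylenedioxy-5β-H,9β-H-BCD-core 19,10-lactone 6β-carboxylate (C4 epimers)
Conditions: KN(SiMe3)2 (1.2 equiv), THF, −78 → 0 °C; then t-BuOH (3 equiv), rt
Reagents that add atoms: none
Why: Intramolecular Michael addition (5-exo-trig) of the propionate enolate to C5, in which the α-oxygen tether forces the C4–C5 bond onto the α face (cis γ-lactone, 5β-H) and reversible protonation leaves the C6 ester β, trans to that bond; the C4 mixture is erased in step 21.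

Step 21
Reactants: 24 lactone with 10β-allyl and 4-methyl groups
Product: 25 as 24 but with C4 quaternary: 4-methyl-4-(1-hydroxyethyl), hydroxyethyl cis to the 10β-allyl group (carbinol epimers)
Conditions: LiN(i-Pr)2 (1.2 equiv), THF, −78 °C; then MeCHO
Reagents that add atoms: acetaldehyde, CC=O
Why: Aldol addition of the lactone enolate on the convex face of the cis-fused lactone/ring-B bicycle, so the new carbon (C3) ends cis to the allyl group and the methyl takes the C18 position.

Step 22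
Reactants: 25 4-(1-hydroxyethyl) lactone
Product: 26 4-methyl-4-vinyl lactone (vinyl cis to the 10β-allyl group)
Conditions: Martin sulfurane, Ph2S[OC(CF3)2Ph]2, CH2Cl2, rt
Reagents that add atoms: none
Why: Martin sulfurane dehydration, in which only the methyl hydrogens can be lost because C4 is quaternary, so the terminal vinyl group forms.

Step 23
Reactants: 26 4-methyl-4-vinyl lactone
Product: 27 benzyl 12-OTBS-16,16-ethylenedioxy-17-nor-gibberell-2-en-7-oate 19,10-lactone
Conditions: (H2IMes)(PCy3)Cl2Ru=CHPh (second-generation Grubbs catalyst, 10 mol%), toluene, 80 °C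
Reagents that add atoms: none
Why: Ring-closing metathesis of the cis-disposed allyl and vinyl groups closes ring A as the bridged cyclohexene with the 2,3-double bond.

Step 24
Reactants: 27 tetracyclic 2-ene
Product: 28 benzyl 2β,3β-dihydroxy-12-OTBS-16,16-ethylenedioxy-17-nor-gibberellan-7-oate 19,10-lactone
Conditions: OsO4 (5 mol%), NMO, acetone/H2O (4:1), rt
Reagents that add atoms: N-methylmorpholine N-oxide, C[N+]1([O-])CCOCC1; water, O
Why: Upjohn syn-dihydroxylation, in which the lactone bridge covers the α face of the 2,3-alkene so both hydroxyls enter from the β face.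

Step 25
Reactants: 28 2β,3β-diol
Product: 29 benzyl 2β,3β-O-isopropylidene-12-OTBS-16-oxo-17-nor-gibberellan-7-oate 19,10-lactone
Conditions: TsOH·H2O (10 mol%), acetone, 2,2-dimethoxypropane (2 equiv), rt
Reagents that add atoms: 2,2-dimethoxypropane, COC(C)(C)OC
Why: Acid-catalysed transketalisation moves the C16 dioxolane onto acetone while the cis-diol is tied up as its acetonide, which protects the 3-hydroxy lactone from retro-aldol opening in step 27.

Step 26
Reactants: 29 16-oxo acetonide benzyl ester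
Product: 30 2β,3β-O-isopropylidene-12-OTBS-16-oxo-17-nor-gibberellan-7-oic acid 19,10-lactone
Conditions: H2 (1 atm), Pd/C (10%), EtOAc, rt
Reagents that add atoms: none
Why: Hydrogenolysis frees the C7 acid at the one stage where no C=C bond is present.

Step 27
Reactants: 30 16-oxo acetonide acid
Product: 31 12-O-TBS-2,3-O-isopropylidene-GA50
Conditions: Ph3PCH3Br (6 equiv), KOt-Bu (5.5 equiv), THF, rt → 50 °C
Reagents that add atoms: methyltriphenylphosphonium bromide (as its ylide), C[P+](c1ccccc1)(c1ccccc1)c1ccccc1.[Br-]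
Why: Wittig methylenation of the C16 ketone, which tolerates the carboxylate and cannot eliminate the 12-silyloxy group because the ketone cannot enolise toward bridgehead C13.

Step 28
Reactants: 31 12-O-TBS-2,3-O-isopropylidene-GA50
Product: 33 GA50, via GA50 2,3-acetonide 32 (not isolated)
Conditions: TBAF, THF, rt; then AcOH/H2O (4:1), 45 °C
Reagents that add atoms: none
Why: Fluoride desilylation while the diol is still masked, then mild aqueous-acid acetonide hydrolysis, conditions that leave the exocyclic alkene, the lactone and every stereocentre untouched.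

**Compound list**
1 | cyclopentane-1,3-dione | O=C1CCC(=O)C1 | starting material
2 | propargyl bromide (3-bromoprop-1-yne) | C#CCBr | starting material
3 | 2-(prop-2-yn-1-yl)cyclopentane-1,3-dione | C#CCC1C(=O)CCC1=O | intermediate
4 | methyl vinyl ketone (but-3-en-2-one) | CC(=O)C=C | starting material
5 | 2-(3-oxobutyl)-2-(prop-2-yn-1-yl)cyclopentane-1,3-dione | C#CCC1(CCC(C)=O)C(=O)CCC1=O | intermediate
6 | (3aS,7aR)-3a-hydroxy-7a-(prop-2-yn-1-yl)hexahydro-1H-indene-1,5(4H)-dione (cis ketol) | C#CC[C@]12CCC(=O)C[C@@]1(O)CCC2=O | intermediate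
7 | (R)-7a-(prop-2-yn-1-yl)-2,3,7,7a-tetrahydro-1H-indene-1,5(6H)-dione | C#CC[C@]12CCC(=O)C=C1CCC2=O | intermediate
8 | (1S,7aR)-1-hydroxy-7a-(prop-2-yn-1-yl)-1,2,3,6,7,7a-hexahydro-5H-inden-5-one | C#CC[C@]12CCC(=O)C=C1CC[C@@H]2O | intermediate
9 | (1S,7aR)-1-(benzyloxy)-7a-(prop-2-yn-1-yl)-1,2,3,6,7,7a-hexahydro-5H-inden-5-one | C#CC[C@]12CCC(=O)C=C1CC[C@@H]2OCc1ccccc1 | intermediate
10 | (1S,7aR)-1-(benzyloxy)-5-(tert-butyldimethylsilyloxy)-7a-(prop-2-yn-1-yl)-2,3,7,7a-tetrahydro-1H-indene | C#CC[C@]12CC=C(O[Si](C)(C)C(C)(C)C)C=C1CC[C@@H]2OCc1ccccc1 | intermediate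
11 | BCD core: 6β-benzyloxy-16-methylidene-9(11)-en-12-one | C=C1C[C@]23C[C@H]1C(=O)C=C2CC[C@@H]3OCc1ccccc1 | intermediate
12 | BCD core: 6β-benzyloxy-9(11)-ene-12,16-dione | O=C1C[C@]23C[C@H]1C(=O)C=C2CC[C@@H]3OCc1ccccc1 | intermediate
13 | BCD core: 6β-benzyloxy-16,16-ethylenedioxy-9(11)-en-12-one | C1COC2(O1)C[C@]34C[C@H]2C(=O)C=C3CC[C@@H]4OCc1ccccc1 | intermediate
14 | BCD core: 6β-benzyloxy-16,16-ethylenedioxy-9(11)-en-12-ol (12R) | C1COC2(O1)C[C@]34C[C@H]2[C@H](O)C=C3CC[C@@H]4OCc1ccccc1 | intermediate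
15 | BCD core: 6β-benzyloxy-16,16-ethylenedioxy-9β-H-12-ol | C1COC2(O1)C[C@]34C[C@H]2[C@H](O)C[C@H]3CC[C@@H]4OCc1ccccc1 | intermediate
16 | BCD core: 6β-benzyloxy-12-OTBS-16,16-ethylenedioxy-9β-H | C1COC2(O1)C[C@]34C[C@H]2[C@H](O[Si](C)(C)C(C)(C)C)C[C@H]3CC[C@@H]4OCc1ccccc1 | intermediate
17 | BCD core: 12-OTBS-16,16-ethylenedioxy-9β-H-6β-ol | C1COC2(O1)C[C@]34C[C@H]2[C@H](O[Si](C)(C)C(C)(C)C)C[C@H]3CC[C@@H]4O | intermediate
18 | BCD core: 12-OTBS-16,16-ethylenedioxy-9β-H-6-one | C1COC2(O1)C[C@]34C[C@H]2[C@H](O[Si](C)(C)C(C)(C)C)C[C@H]3CCC4=O | intermediate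
19 | BCD core: 12-OTBS-16,16-ethylenedioxy-9β-H-5-en-6-yl triflate | C1COC2(O1)C[C@]34C[C@H]2[C@H](O[Si](C)(C)C(C)(C)C)C[C@H]3CC=C4OS(=O)(=O)C(F)(F)F | intermediate
20 | benzyl BCD-core 12-OTBS-16,16-ethylenedioxy-9β-H-5-ene-6-carboxylate | C1COC2(O1)C[C@]34C[C@H]2[C@H](O[Si](C)(C)C(C)(C)C)C[C@H]3CC=C4C(=O)OCc1ccccc1 | intermediate
21 | benzyl BCD-core 12-OTBS-16,16-ethylenedioxy-9β-H-10-oxo-5-ene-6-carboxylate | C1COC2(O1)C[C@]34C[C@H]2[C@H](O[Si](C)(C)C(C)(C)C)C[C@H]3C(=O)C=C4C(=O)OCc1ccccc1 | intermediate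
22 | benzyl BCD-core 10β-allyl-10α-hydroxy-12-OTBS-16,16-ethylenedioxy-9β-H-5-ene-6-carboxylate | C1COC2(O1)C[C@]34C[C@H]2[C@H](O[Si](C)(C)C(C)(C)C)C[C@H]3[C@](O)(CC=C)C=C4C(=O)OCc1ccccc1 | intermediate
23 | 10α-propionate of 22 | C1COC2(O1)C[C@]34C[C@H]2[C@H](O[Si](C)(C)C(C)(C)C)C[C@H]3[C@](OC(=O)CC)(CC=C)C=C4C(=O)OCc1ccccc1 | intermediate
24 | benzyl 10β-allyl-4-methyl-12-OTBS-16,16-ethylenedioxy-5β-H,9β-H-BCD-core 19,10-lactone 6β-carboxylate (C4 epimers) | C1COC2(O1)C[C@]34C[C@H]2[C@H](O[Si](C)(C)C(C)(C)C)C[C@H]3[C@@]5(CC=C)OC(=O)C(C)[C@H]5[C@@H]4C(=O)OCc1ccccc1 | intermediate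
25 | 4-methyl-4-(1-hydroxyethyl) lactone, hydroxyethyl cis to 10β-allyl (carbinol epimers) | C1COC2(O1)C[C@]34C[C@H]2[C@H](O[Si](C)(C)C(C)(C)C)C[C@H]3[C@@]5(CC=C)OC(=O)[C@](C)(C(C)O)[C@H]5[C@@H]4C(=O)OCc1ccccc1 | intermediate
26 | 4-methyl-4-vinyl lactone, vinyl cis to 10β-allyl | C1COC2(O1)C[C@]34C[C@H]2[C@H](O[Si](C)(C)C(C)(C)C)C[C@H]3[C@@]5(CC=C)OC(=O)[C@](C)(C=C)[C@H]5[C@@H]4C(=O)OCc1ccccc1 | intermediate
27 | benzyl 12-OTBS-16,16-ethylenedioxy-17-nor-gibberell-2-en-7-oate 19,10-lactone | C1COC2(O1)C[C@]34C[C@H]2[C@H](O[Si](C)(C)C(C)(C)C)C[C@H]3[C@@]56CC=C[C@@](C)(C(=O)O5)[C@H]6[C@@H]4C(=O)OCc1ccccc1 | intermediate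
28 | benzyl 2β,3β-dihydroxy-12-OTBS-16,16-ethylenedioxy-17-nor-gibberellan-7-oate 19,10-lactone | C1COC2(O1)C[C@]34C[C@H]2[C@H](O[Si](C)(C)C(C)(C)C)C[C@H]3[C@@]56C[C@H](O)[C@H](O)[C@@](C)(C(=O)O5)[C@H]6[C@@H]4C(=O)OCc1ccccc1 | intermediate
29 | benzyl 2β,3β-O-isopropylidene-12-OTBS-16-oxo-17-nor-gibberellan-7-oate 19,10-lactone | O=C1C[C@]23C[C@H]1[C@H](O[Si](C)(C)C(C)(C)C)C[C@H]2[C@@]45C[C@@H]6OC(C)(C)O[C@@H]6[C@@](C)(C(=O)O4)[C@H]5[C@@H]3C(=O)OCc1ccccc1 | intermediate
30 | 2β,3β-O-isopropylidene-12-OTBS-16-oxo-17-nor-gibberellan-7-oic acid 19,10-lactone | O=C1C[C@]23C[C@H]1[C@H](O[Si](C)(C)C(C)(C)C)C[C@H]2[C@@]45C[C@@H]6OC(C)(C)O[C@@H]6[C@@](C)(C(=O)O4)[C@H]5[C@@H]3C(=O)O | intermediate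
31 | 12-O-TBS-2,3-O-isopropylidene-GA50 | C=C1C[C@]23C[C@H]1[C@H](O[Si](C)(C)C(C)(C)C)C[C@H]2[C@@]45C[C@@H]6OC(C)(C)O[C@@H]6[C@@](C)(C(=O)O4)[C@H]5[C@@H]3C(=O)O | intermediate
32 | GA50 2,3-acetonide | C=C1C[C@]23C[C@H]1[C@H](O)C[C@H]2[C@@]45C[C@@H]6OC(C)(C)O[C@@H]6[C@@](C)(C(=O)O4)[C@H]5[C@@H]3C(=O)O | intermediate
33 | GA50 (2β,3β,12-trihydroxy-20-norgibberell-16-ene-7,19-dioic acid 19,10-lactone, as in the given SMILES) | C=C1C[C@]23C[C@H]1[C@H](O)C[C@H]2[C@@]12C[C@H](O)[C@H](O)[C@@](C)(C(=O)O1)[C@H]2[C@@H]3C(=O)O | target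

**Step count and risks**

Total steps: 28. Longest linear sequence: 28 (the route is fully linear from 1).

The three steps most likely to fail:

The directed hydrogenation of 14 to 15 (step 11) is the most exposed. The iridium catalyst has to bind the 12-OH and the C9=C11 bond on the face that also carries the C15–C16 bridge and its dioxolane; if binding is too slow, undirected addition from the open face would give the 9-epimer. The fallback changes the order of events and the way the two ketones are told apart. It sets out from dione 12, before ketalisation. A ketoreductase chosen for the conjugated C12 carbonyl (over the saturated C16 ketone) gives hydroxy enone F1, in which C16 is still a flat carbonyl and the directing face is less crowded. Hydrogenation with [Ir(cod)(PCy3)(py)]PF6 then gives saturated hydroxy ketone F2, and Noyori ketalisation of the C16 ketone comes back to the route at 15.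

The allylic oxidation of 20 to 21 (step 17) relies on radical C–H oxidation next to an electron-poor alkene, in the presence of a benzyl ester and a ketal. The fallback replaces it with an anionic oxygenation and an oxidative 1,3-transposition. It sets out from 20: γ-deprotonation at C10 with LiN(i-Pr)2 and α-hydroxylation of the dienolate at C6 with 2-(phenylsulfonyl)-3-phenyloxaziridine gives tertiary allylic alcohol F3 (6-hydroxy-5(10)-ene ester). Babler–Dauben oxidation with pyridinium chlorochromate then moves the oxygen to C10 and the double bond back to C5=C6, returning to the route at 21.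

The ring-closing metathesis of 26 to 27 (step 23) has to engage a neopentyl-type vinyl group and form a bridged ring. The fallback is an aldol ring closure of the Mander type. It sets out from 24: hydroboration–oxidation of the allyl group (9-BBN, then NaBO3) gives primary alcohol F4, and Dess–Martin oxidation gives aldehyde F5. Catalytic KOt-Bu in t-BuOH/THF closes ring A by aldol addition of the lactone C4 enolate to C3 (the tether fixes C4) to give 3-hydroxy lactone F6. Dehydration with Martin sulfurane can only go toward C2 and comes back to the route at 27.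

**Further compounds**
F1 | step 11 | BCD core: 6β-benzyloxy-12-hydroxy-9(11)-en-16-one (12-OH syn to the C15–C16 bridge) | O=C1C[C@]23C[C@H]1[C@H](O)C=C2CC[C@@H]3OCc1ccccc1
F2 | step 11 | BCD core: 6β-benzyloxy-12-hydroxy-9β-H-16-one | O=C1C[C@]23C[C@H]1[C@H](O)C[C@H]2CC[C@@H]3OCc1ccccc1
F3 | step 17 | benzyl BCD-core 6-hydroxy-12-OTBS-16,16-ethylenedioxy-9β-H-5(10)-ene-6-carboxylate (C6 epimers) | C1COC2(O1)C[C@]34C[C@H]2[C@H](O[Si](C)(C)C(C)(C)C)C[C@H]3C=CC4(O)C(=O)OCc1ccccc1
F4 | step 23 | 24 with the 10β-allyl group turned into 10β-(3-hydroxypropyl) | C1COC2(O1)C[C@]34C[C@H]2[C@H](O[Si](C)(C)C(C)(C)C)C[C@H]3[C@@]5(CCCO)OC(=O)C(C)[C@H]5[C@@H]4C(=O)OCc1ccccc1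
F5 | step 23 | 24 with the 10β-allyl group turned into 10β-(3-oxopropyl) | C1COC2(O1)C[C@]34C[C@H]2[C@H](O[Si](C)(C)C(C)(C)C)C[C@H]3[C@@]5(CCC=O)OC(=O)C(C)[C@H]5[C@@H]4C(=O)OCc1ccccc1
F6 | step 23 | benzyl 3-hydroxy-12-OTBS-16,16-ethylenedioxy-17-nor-gibberellan-7-oate 19,10-lactone (C3 epimers) | C1COC2(O1)C[C@]34C[C@H]2[C@H](O[Si](C)(C)C(C)(C)C)C[C@H]3[C@@]56CCC(O)[C@@](C)(C(=O)O5)[C@H]6[C@@H]4C(=O)OCc1ccccc1
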